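The runs were computed from invented constants; scatter was added.

Time came first. By the first reading, at 1.33 h, Saturday's flask showed 97.4% target and 1.3% starting material, so the target formed early and then slowly drained away. At 20.0 h, Saturday's flask read 74.2% and Tuesday's 74.3%, from charges of 13 mM and 10 mM. A percentage loss that ignores the charge is first order in target.

in all of them: temperature 37 °C
- Saturday's: starting material 13 mM; free enzyme 0.15 µM; run made earlier
- Tuesday's: starting material 10 mM; free enzyme 0.15 µM; run made earlier
- ochre: starting material 20 mM; free enzyme 0.040 µM; time 100 h
- blue: starting material 20 mM; free enzyme 0.15 µM; time 50 h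

| run | time / h | target / % | starting material / % |
|---|---|---|---|
| Saturday's | 1.33 | 97.4 | 1.3 |
| Saturday's | 2.00 | 96.3 | 0 |
| Saturday's | 3.00 | 94.2 | 1.1 |
| Saturday's | 5.00 | 93.3 | 0 |
| Saturday's | 8.00 | 87.2 | 1.7 |
| Saturday's | 12.0 | 82.7 | 0 |
| Saturday's | 20.0 | 74.2 | 0 |
| Tuesday's | 1.33 | 97.0 | 0.8 |
| Tuesday's | 2.00 | 97.2 | 0.7 |
| Tuesday's | 3.00 | 96.8 | 1.0 |
| Tuesday's | 5.00 | 92.9 | 0.6 |
| Tuesday's | 8.00 | 87.8 | 0.6 |
| Tuesday's | 12.0 | 82.9 | 0 |
| Tuesday's | 20.0 | 74.3 | 0.7 |

(scatter of a reading: 1 percentage point)

- on the list of suspects stand: free enzyme -> unfolded enzyme; starting material + free enzyme -> target + free enzyme; target + free enzyme <-> isomer of the product + free enzyme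
- no earlier run changes the charge of free enzyme; that part of a forecast is a guess

- which one finishes higher in amount of target, in percent of the starting material charged ("neither" within 2 percentage points) (ochre / blue / neither)
- amount of target at the end, in percent of the starting material charged, ochre
- amount of target at the end, in percent of the starting material charged, blue

The suspect step that consumes target runs on free enzyme, so I treated the loss as pseudo-first-order and reckoned in dose, meaning enzyme concentration times time. No run had changed the enzyme, so this was a guess. I wrote n for a flask's dose divided by the dose of those runs at their last reading, and S for the surviving share of target per unit of n, 74.2%. Ochre has n = 1.33 and blue n = 2.50, less dose in ochre. Scaling Saturday's first reading by charge and enzyme gave ochre's starting material 7.67 h, far inside its 100 h.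

I then solved two extreme flasks. In the low one the loss keeps its pace, so target is S^n: 67.2% in ochre and 47.4% in blue. In the high one the loss stops at the last reading, leaving 74.2% in both. A way back or a dying enzyme moves a flask up from the low extreme, but the readings, with their scatter of 1 percentage point, showed no levelling I could trust. I therefore put each flask between its two extremes, with ochre higher.

The forecast gave ochre, with 73% for ochre and 52% for blue, on the ground that “What matters is therefore enzyme × time”.

The flasks gave 68.5% in ochre and 49.6% in blue, so ochre finished higher.

    free enzyme → unfolded enzyme (k = 1.50 × 10⁻⁷ /s, Ea = 216 kJ/mol)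
    starting material + free enzyme → target + free enzyme, rate k2*[starting material]^1.5*[free enzyme]/(1 + ([starting material]/Kh2)^1.5) (9.50 mM, k = 2.30 × 10⁵ /M^1.5/s, Ea = 24.0 kJ/mol)
    target + free enzyme ⇌ isomer of the product + free enzyme, rate k3*[free enzyme]*[target] forward; the back reaction follows from the equilibrium constant (K = 8.10, k = 28.0 /M/s, Ea = 43.0 kJ/mol, ΔH = −12.0 kJ/mol)
    (constants at 37 °C)

The gap came mainly from ochre's smaller charge of free enzyme: with blue's charge, ochre held 28.1% at 100 h. The missing target stood as isomer of the product, 31.5% in ochre and 50.4% in blue. S^n lay below the flask by 1.2 points in ochre and 2.1 points in blue. Blue left until 5.0 d reached n = 6.00, where S^n gives 16.7%, and that flask held 23.4%.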